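**Retrosynthetic overview**
1. Target ⇐ bis-silyl ether ⇐ aryl ketone at the exocyclic benzylic carbon (catalyst-controlled reduction sets the carbinol) ⇐ lactol (one oxidation gives both the lactone C2=O and the ketone).
2. Lactol ⇐ 1,2-oxasilolane aldehyde by Tamao oxidation: the C–Si bond becomes the C5–O1 bond, the silicon tether is excised and the oxolane ring closes by itself.
3. Key disconnection: the C5–C4 bond and the C2–C3 bond of the lactone, made together across the C=C of an (E)-1,4-diarylbut-2-en-1-ol by a silicon-tethered CH2 radical and CO (alkene + CH2 + CO joined around the lactone core).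
4. Enabling feature: the carbinol oxygen on the benzylic carbon attached to C4 and the ring oxygen O1 on C5 stand 1,3 to each other across C4 (a masked 2-substituted 1,3-diol). An O–SiMe2–CH2 tether from the carbinol oxygen therefore reaches C4 by 5-exo closure, and its C–Si bond is later oxidised to C5–OH.
5. Ring order: temporary 1,2-oxasilolane (key step), then the oxolane as lactol and lactone; the allylic alcohol comes from a vanillin-derived aldehyde and a 3-arylpropyne by asymmetric alkenylzinc addition.

Key step: step 7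

Remark: the target is read as (3R,4R)-4-[(S)-hydroxy(4-hydroxy-3-methoxyphenyl)methyl]-3-[(4-hydroxy-3-methoxyphenyl)methyl]oxolan-2-one (trans lactone). Lactone numbering O1, C2 (carbonyl), C3, C4, C5 is used throughout. Ar = 3-methoxy-4-[tri(propan-2-yl)silyloxy]phenyl; TIPS = tri(propan-2-yl)silyl. The radical cyclization is expected to place the aryl group and the new exocyclic carbon trans on the oxasilolane, which is the wrong relative configuration at the carbinol for the target. The route therefore starts from the (R)-carbinol, uses it only to set C4, and resets the carbinol to (S) by oxidation and reduction (steps 9 and 10).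

**Step 1**
Reactants: 1 vanillin (4-hydroxy-3-methoxybenzaldehyde)
Product: 2 3-methoxy-4-[tri(propan-2-yl)silyloxy]benzaldehyde
Conditions: TIPSCl, imidazole, DMF, 23 °C
Reagents that add atoms: triisopropylsilyl chloride, CC(C)[Si](Cl)(C(C)C)C(C)C
Why: Standard phenol silylation; the bulky aryl silyl ether should survive organozinc, radical, peroxide and borane conditions and can be removed at the end with buffered fluoride, avoiding the acid or hydrogenolysis that the p-oxygenated benzylic alcohol of the target would not tolerate.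

**Step 2**
Reactants: 3 4-bromo-2-methoxyphenol
Product: 4 (4-bromo-2-methoxyphenoxy)tri(propan-2-yl)silane
Conditions: TIPSCl, imidazole, DMF, 23 °C
Reagents that add atoms: triisopropylsilyl chloride, CC(C)[Si](Cl)(C(C)C)C(C)C
Why: Same phenol silylation as in step 1, giving an aryl bromide ready for Grignard formation.

**Step 3**
Reactants: 4 (4-bromo-2-methoxyphenoxy)tri(propan-2-yl)silane; 5 3-bromo-1-(trimethylsilyl)prop-1-yne
Product: 7 {2-methoxy-4-[3-(trimethylsilyl)prop-2-yn-1-yl]phenoxy}tri(propan-2-yl)silane, via arylmagnesium bromide 6 (not isolated)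
Conditions: Mg, THF, 45 °C; then 5, CuBr·SMe2 (5 mol %), THF, −20 → 23 °C
Reagents that add atoms: none
Why: Grignard formation from the electron-rich aryl bromide and copper-catalysed SN2 coupling at the propargylic bromide; the C-silyl cap blocks the SN2′ (allene) pathway and acetylide formation.

**Step 4**
Reactants: 7 {2-methoxy-4-[3-(trimethylsilyl)prop-2-yn-1-yl]phenoxy}tri(propan-2-yl)silane
Product: 8 [2-methoxy-4-(prop-2-yn-1-yl)phenoxy]tri(propan-2-yl)silane
Conditions: AgNO3 (10 mol %), acetone/H2O, 23 °C
Reagents that add atoms: none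
Why: Silver-catalysed protodesilylation of the alkynyl–silicon bond under neutral conditions, which should leave the aryl silyl ether intact and avoid base-induced propargyl-to-allene isomerisation.

**Step 5**
Reactants: 8 [2-methoxy-4-(prop-2-yn-1-yl)phenoxy]tri(propan-2-yl)silane; 2 3-methoxy-4-[tri(propan-2-yl)silyloxy]benzaldehyde
Product: 11 (1R,2E)-1,4-bis(Ar)but-2-en-1-ol, via alkenyldicyclohexylborane 9 (not isolated), via alkenyl(methyl)zinc 10 (not isolated)
Conditions: Cy2BH, toluene, 0 → 23 °C; Me2Zn, (+)-MIB [(2R)-3-exo-morpholinoisoborneol, 5 mol %], −78 °C; then 2, −20 → 0 °C; aq. NH4Cl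
Reagents that add atoms: none
Why: Catalytic asymmetric alkenylzinc addition to an aryl aldehyde: syn, anti-Markovnikov hydroboration fixes the E geometry, boron-to-zinc exchange gives the alkenylzinc, and the amino alcohol ligand (the enantiomer of the one that gives (S)-carbinols) should direct Re-face addition to set the (R)-carbinol.

**Step 6**
Reactants: 11 (1R,2E)-1,4-bis(Ar)but-2-en-1-ol; 12 (bromomethyl)chlorodimethylsilane
Product: 13 (bromomethyl){[(1R,2E)-1,4-bis(Ar)but-2-en-1-yl]oxy}dimethylsilane
Conditions: Et3N, DMAP (5 mol %), CH2Cl2, 0 °C; used without chromatography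
Reagents that add atoms: none
Why: Silylation of the secondary alcohol under basic conditions installs the radical precursor without ionising the allylic benzylic C–O bond, so the stereocentre is untouched.

**Step 7**
Reactants: 13 (bromomethyl){[(1R,2E)-1,4-bis(Ar)but-2-en-1-yl]oxy}dimethylsilane; 14 carbon monoxide
Product: 15 (2RS)-2-[(4S,5R)-5-Ar-2,2-dimethyl-1,2-oxasilolan-4-yl]-3-Ar-propanal
Conditions: (Me3Si)3SiH (1.3 equiv), AIBN (0.2 equiv), CO (30 atm), C6H6 (0.02 M), 80 °C
Reagents that add atoms: none
Why: Proposed new method: the silyl radical from (Me3Si)3SiH abstracts bromine from 13, the α-silylmethyl radical closes the 1,2-oxasilolane by 5-exo-trig attack on the alkene carbon next to the carbinol (future lactone C4, making the C5–C4 bond), the secondary alkyl radical left on the distal carbon (future C3) captures CO (making the C2–C3 bond), and the acyl radical takes hydrogen from the silane to give the aldehyde and carry the chain. The closest known reaction types are the radical cyclization of (bromomethyl)dimethylsilyl ethers of allylic alcohols (Nishiyama–Stork type) and the hydride-mediated radical carbonylation of alkyl halides under CO pressure, including cyclization–formylation cascades of carbon-tethered haloalkenes; the two have not been merged on a silyl ether tether, which is why the step is labelled. Ring closure: 5-exo rather than 6-endo, secured by the arylmethyl substituent on the distal alkene carbon. Stereocontrol: the new ring stereocentre (oxasilolane C4) is set by the (R)-carbinol carbon through a chair-like Beckwith–Houk transition state with the aryl group pseudo-equatorial, which places the aryl group and the new exocyclic carbon trans (4S,5R); the formyl-bearing carbon forms without control and is corrected in step 8. Selectivity needed: ring closure must outrun CO capture by the first radical, and CO capture must outrun hydrogen transfer to the cyclised radical; high dilution, the slow hydrogen donor (Me3Si)3SiH and a moderate CO pressure are chosen for this, and CO capture by the silyl-stabilised first radical is reversible, so that material can still drain through cyclization.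

**Step 8**
Reactants: 15 (2RS)-2-[(4S,5R)-5-Ar-2,2-dimethyl-1,2-oxasilolan-4-yl]-3-Ar-propanal
Product: 17 (3R,4R)-4-[(R)-hydroxy(Ar)methyl]-3-(Ar-methyl)oxolan-2-ol (mixture of anomers), via open-chain dihydroxy aldehyde 16 (not isolated)
Conditions: H2O2 (30 % aq.), KHCO3, THF/MeOH (1:1), 40 °C; aq. Na2S2O3; then DBU (0.3 equiv), THF, 23 °C
Reagents that add atoms: hydrogen peroxide, OO
Why: Tamao–Kumada oxidation of the alkoxy-activated C–Si bond unveils the primary alcohol and frees the carbinol, the γ-hydroxy aldehyde closes spontaneously to the five-membered lactol (which also masks the aldehyde from peroxide), and DBU equilibrates the aldehyde α-carbon through the open form toward the 3,4-trans lactol closed through the primary hydroxyl, which avoids the cis aryl/hydroxymethyl contact of the alternative ring.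

**Step 9**
Reactants: 17 (3R,4R)-4-[(R)-hydroxy(Ar)methyl]-3-(Ar-methyl)oxolan-2-ol
Product: 18 (3R,4R)-4-(Ar-carbonyl)-3-(Ar-methyl)oxolan-2-one
Conditions: Dess–Martin periodinane (3 equiv), CH2Cl2, 0 → 23 °C
Reagents that add atoms: none
Why: Dess–Martin oxidation should convert the lactol into the γ-lactone and the benzylic alcohol into the aryl ketone in one non-basic operation, so neither C3 nor the now enolisable C4 epimerises and the β-acyloxy ketone does not eliminate.

**Step 10**
Reactants: 18 (3R,4R)-4-(Ar-carbonyl)-3-(Ar-methyl)oxolan-2-one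
Product: 19 (3R,4R)-4-[(S)-hydroxy(Ar)methyl]-3-(Ar-methyl)oxolan-2-one
Conditions: (R)-2-methyl-CBS-oxazaborolidine (0.3 equiv), BH3·SMe2 (1.2 equiv), THF, −30 °C; MeOH
Reagents that add atoms: none
Why: Corey–Bakshi–Shibata reduction: the (R)-oxazaborolidine should deliver hydride to the aryl ketone with the aryl group as the large substituent to give the (S)-carbinol, a sense that coincides with Felkin–Anh attack anti to the C3 branch of the ring, while the non-basic medium spares the lactone and the C4 centre.

**Step 11**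
Reactants: 19 (3R,4R)-4-[(S)-hydroxy(Ar)methyl]-3-(Ar-methyl)oxolan-2-one
Product: 20 (3R,4R)-4-[(S)-hydroxy(4-hydroxy-3-methoxyphenyl)methyl]-3-[(4-hydroxy-3-methoxyphenyl)methyl]oxolan-2-one
Conditions: TBAF, AcOH (1:1, 2.5 equiv each), THF, 0 °C
Reagents that add atoms: none
Why: Fluoride cleavage of the two aryl silyl ethers, with acetic acid keeping the phenols protonated so that neither quinone methide formation from the p-hydroxybenzylic alcohol nor lactone opening should occur.

**Compound list**
1 | vanillin (4-hydroxy-3-methoxybenzaldehyde) | COc1cc(C=O)ccc1O | starting material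
2 | 3-methoxy-4-[tri(propan-2-yl)silyloxy]benzaldehyde | COc1cc(C=O)ccc1O[Si](C(C)C)(C(C)C)C(C)C | intermediate
3 | 4-bromo-2-methoxyphenol | COc1cc(Br)ccc1O | starting material
4 | (4-bromo-2-methoxyphenoxy)tri(propan-2-yl)silane | COc1cc(Br)ccc1O[Si](C(C)C)(C(C)C)C(C)C | intermediate
5 | 3-bromo-1-(trimethylsilyl)prop-1-yne | C[Si](C)(C)C#CCBr | starting material
6 | {3-methoxy-4-[tri(propan-2-yl)silyloxy]phenyl}magnesium bromide | COc1cc([Mg]Br)ccc1O[Si](C(C)C)(C(C)C)C(C)C | intermediate (not isolated)
7 | {2-methoxy-4-[3-(trimethylsilyl)prop-2-yn-1-yl]phenoxy}tri(propan-2-yl)silane | COc1cc(CC#C[Si](C)(C)C)ccc1O[Si](C(C)C)(C(C)C)C(C)C | intermediate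
8 | [2-methoxy-4-(prop-2-yn-1-yl)phenoxy]tri(propan-2-yl)silane | COc1cc(CC#C)ccc1O[Si](C(C)C)(C(C)C)C(C)C | intermediate
9 | dicyclohexyl[(E)-3-Ar-prop-1-en-1-yl]borane | COc1cc(C/C=C/B(C2CCCCC2)C2CCCCC2)ccc1O[Si](C(C)C)(C(C)C)C(C)C | intermediate (not isolated)
10 | methyl[(E)-3-Ar-prop-1-en-1-yl]zinc | COc1cc(C/C=C/[Zn]C)ccc1O[Si](C(C)C)(C(C)C)C(C)C | intermediate (not isolated)
11 | (1R,2E)-1,4-bis(Ar)but-2-en-1-ol | COc1cc(C/C=C/[C@@H](O)c2ccc(O[Si](C(C)C)(C(C)C)C(C)C)c(OC)c2)ccc1O[Si](C(C)C)(C(C)C)C(C)C | intermediate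
12 | (bromomethyl)chlorodimethylsilane | C[Si](C)(Cl)CBr | starting material
13 | (bromomethyl){[(1R,2E)-1,4-bis(Ar)but-2-en-1-yl]oxy}dimethylsilane | COc1cc(C/C=C/[C@@H](O[Si](C)(C)CBr)c2ccc(O[Si](C(C)C)(C(C)C)C(C)C)c(OC)c2)ccc1O[Si](C(C)C)(C(C)C)C(C)C | intermediate
14 | carbon monoxide | [C-]#[O+] | starting material
15 | (2RS)-2-[(4S,5R)-5-Ar-2,2-dimethyl-1,2-oxasilolan-4-yl]-3-Ar-propanal (both C-2 epimers) | C[Si]1(C)C[C@@H](C(Cc2ccc(O[Si](C(C)C)(C(C)C)C(C)C)c(OC)c2)C=O)[C@H](c2ccc(O[Si](C(C)C)(C(C)C)C(C)C)c(OC)c2)O1 | intermediate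
16 | (3R,4R)-4-Ar-4-hydroxy-3-(hydroxymethyl)-2-(Ar-methyl)butanal (both C-2 epimers) | O=CC(Cc1ccc(O[Si](C(C)C)(C(C)C)C(C)C)c(OC)c1)[C@H](CO)[C@@H](O)c1ccc(O[Si](C(C)C)(C(C)C)C(C)C)c(OC)c1 | intermediate (not isolated)
17 | (3R,4R)-4-[(R)-hydroxy(Ar)methyl]-3-(Ar-methyl)oxolan-2-ol (anomers) | COc1cc(C[C@H]2C(O)OC[C@@H]2[C@@H](O)c2ccc(O[Si](C(C)C)(C(C)C)C(C)C)c(OC)c2)ccc1O[Si](C(C)C)(C(C)C)C(C)C | intermediate
18 | (3R,4R)-4-(Ar-carbonyl)-3-(Ar-methyl)oxolan-2-one | COc1cc(C[C@H]2C(=O)OC[C@@H]2C(=O)c2ccc(O[Si](C(C)C)(C(C)C)C(C)C)c(OC)c2)ccc1O[Si](C(C)C)(C(C)C)C(C)C | intermediate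
19 | (3R,4R)-4-[(S)-hydroxy(Ar)methyl]-3-(Ar-methyl)oxolan-2-one | COc1cc(C[C@H]2C(=O)OC[C@@H]2[C@H](O)c2ccc(O[Si](C(C)C)(C(C)C)C(C)C)c(OC)c2)ccc1O[Si](C(C)C)(C(C)C)C(C)C | intermediate
20 | (3R,4R)-4-[(S)-hydroxy(4-hydroxy-3-methoxyphenyl)methyl]-3-[(4-hydroxy-3-methoxyphenyl)methyl]oxolan-2-one | COc1cc(C[C@H]2C(=O)OC[C@@H]2[C@H](O)c2ccc(O)c(OC)c2)ccc1O | target

**Totals**
Total step count: 11. Longest linear sequence: 10 steps (3 → 4 → 7 → 8 → 11 → 13 → 15 → 17 → 18 → 19 → 20; step 1 feeds in at step 5).

**Steps most likely to fail**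

Step 7 (bears the label). What may go wrong: CO capture by the first radical before ring closure, hydrogen transfer to the cyclised radical before CO capture, or 6-endo closure, each draining material away from the aldehyde. Fallback by known chemistry (tandem conjugate addition–alkylation on a chiral butenolide), setting out from 2 and coming back at 18: thioacetalisation of 2 with propane-1,3-dithiol (cat. I2, CH2Cl2) should give 2-Ar-1,3-dithiane F1. Separately, NaBH4 reduction of 2 should give the benzylic alcohol Ar-methanol F2, and an Appel reaction (CBr4, PPh3) the benzylic bromide Ar-methyl bromide F3. Lithiation of F1 (n-BuLi, THF, −78 °C), conjugate addition to commercial (5R)-5-[(1R,2S,5R)-menthyloxy]furan-2(5H)-one anti to the menthyloxy group, and trapping of the lactone enolate with F3 anti to the new substituent should give the all-trans adduct (3R,4R,5R)-3-(Ar-methyl)-4-(2-Ar-1,3-dithian-2-yl)-5-menthyloxyoxolan-2-one F4. Reduction of the acetal carbon to the lactone methylene with loss of menthol (NaBH4, KOH, aq. EtOH, then mild acid; any phenol set free is re-silylated with TIPSCl and imidazole) should give the dithianyl lactone (3R,4R)-3-(Ar-methyl)-4-(2-Ar-1,3-dithian-2-yl)oxolan-2-one F5. Dithiane hydrolysis (MeI, CaCO3, aq. MeCN) should then give 18.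

Step 8. What may go wrong: oxidation of the open-chain aldehyde by alkaline peroxide before it is masked as the lactol, cleavage of the aryl silyl ethers by hydroperoxide, and incomplete convergence on the trans lactol because the C-3 epimer can close through the benzylic hydroxyl instead. Fallback at the carboxyl oxidation level, setting out from 15 and coming back at 18: Pinnick oxidation (NaClO2, NaH2PO4, 2-methylbut-2-ene, t-BuOH/H2O) should give the acid 2-[(4S,5R)-5-Ar-2,2-dimethyl-1,2-oxasilolan-4-yl]-3-Ar-propanoic acid F6, which is inert to peroxide. Tamao oxidation (H2O2, KHCO3, THF/MeOH), acidification to pH 4 (lactonisation through the primary hydroxyl) and epimerisation of C3 with DBU (toluene, 60 °C) should give the trans lactone (3R,4R)-4-[(R)-hydroxy(Ar)methyl]-3-(Ar-methyl)oxolan-2-one F7. Dess–Martin oxidation of its only free hydroxyl should give 18.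

Step 10. What may go wrong: insufficient facial selectivity if catalyst control and the substrate's own bias turn out to oppose each other, or competing reduction of the lactone. Fallback by SN2 inversion instead of face-selective hydride delivery, setting out from 17 and coming back at 19: Ag2CO3 on Celite (benzene, reflux) should oxidise only the lactol and give the (R)-carbinol lactone (compound F7 of the preceding fallback). Mitsunobu esterification with 4-nitrobenzoic acid (PPh3, DIAD, THF, 0 °C) should invert the carbinol to the ester (3R,4R)-4-[(S)-(4-nitrobenzoyloxy)(Ar)methyl]-3-(Ar-methyl)oxolan-2-one F8. Mild methanolysis (NaN3, MeOH, 40 °C) should give 19.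

**Further compounds**
F1 | step 7 | 2-Ar-1,3-dithiane | COc1cc(C2SCCCS2)ccc1O[Si](C(C)C)(C(C)C)C(C)C
F2 | step 7 | {3-methoxy-4-[tri(propan-2-yl)silyloxy]phenyl}methanol | COc1cc(CO)ccc1O[Si](C(C)C)(C(C)C)C(C)C
F3 | step 7 | [4-(bromomethyl)-2-methoxyphenoxy]tri(propan-2-yl)silane | COc1cc(CBr)ccc1O[Si](C(C)C)(C(C)C)C(C)C
F4 | step 7 | (3R,4R,5R)-3-(Ar-methyl)-4-(2-Ar-1,3-dithian-2-yl)-5-[(1R,2S,5R)-menthyloxy]oxolan-2-one | COc1cc(C[C@H]2C(=O)O[C@@H](O[C@@H]3C[C@H](C)CC[C@H]3C(C)C)[C@@H]2C4(SCCCS4)c5ccc(O[Si](C(C)C)(C(C)C)C(C)C)c(OC)c5)ccc1O[Si](C(C)C)(C(C)C)C(C)C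
F5 | step 7 | (3R,4R)-3-(Ar-methyl)-4-(2-Ar-1,3-dithian-2-yl)oxolan-2-one | COc1cc(C[C@H]2C(=O)OC[C@@H]2C4(SCCCS4)c5ccc(O[Si](C(C)C)(C(C)C)C(C)C)c(OC)c5)ccc1O[Si](C(C)C)(C(C)C)C(C)C
F6 | step 8 | (2RS)-2-[(4S,5R)-5-Ar-2,2-dimethyl-1,2-oxasilolan-4-yl]-3-Ar-propanoic acid | C[Si]1(C)C[C@@H](C(Cc2ccc(O[Si](C(C)C)(C(C)C)C(C)C)c(OC)c2)C(=O)O)[C@H](c2ccc(O[Si](C(C)C)(C(C)C)C(C)C)c(OC)c2)O1
F7 | step 8 | (3R,4R)-4-[(R)-hydroxy(Ar)methyl]-3-(Ar-methyl)oxolan-2-one | COc1cc(C[C@H]2C(=O)OC[C@@H]2[C@@H](O)c2ccc(O[Si](C(C)C)(C(C)C)C(C)C)c(OC)c2)ccc1O[Si](C(C)C)(C(C)C)C(C)C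
F8 | step 10 | (3R,4R)-4-[(S)-(4-nitrobenzoyloxy)(Ar)methyl]-3-(Ar-methyl)oxolan-2-one | COc1cc(C[C@H]2C(=O)OC[C@@H]2[C@H](OC(=O)c2ccc(cc2)[N+](=O)[O-])c2ccc(O[Si](C(C)C)(C(C)C)C(C)C)c(OC)c2)ccc1O[Si](C(C)C)(C(C)C)C(C)C
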